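The whole plan rests on cutting the saturated nonadecyl chain carried by C2 of the quinone ring between C2' and C3', a bond flanked only by methylene groups, so that both termini can be taken from carboxylic acids. A mixed Kolbe electrolysis joins the 2-arylethyl and heptadecyl radicals in one operation, forming this single C–C bond without closing a ring or creating a stereocentre. The ring enters as its hydroquinone bis-pivalate, 3-[2,5-bis(pivaloyloxy)phenyl]propanoic acid, electron-poor enough to outlast the anode. It is assembled from 2,5-dihydroxybenzaldehyde by acylation, Wittig extension and hydrogenation, and the quinone is unveiled at the end by methanolysis and FeCl3 oxidation.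

Key step: step 4

Remark: the target is achiral. Ring atoms are numbered as in the quinone (carbonyls C1 and C4, chain on C2) and chain atoms C1' to C19' outward from the ring.

Remark: acid 6 is deliberately not made by opening 6-hydroxy-3,4-dihydrocoumarin, because an ortho phenol left unacylated, or a mixed anhydride formed at the carboxylate, would reclose to that lactone.

Step 1
Reactants: 1 2,5-dihydroxybenzaldehyde; 2 pivaloyl chloride
Product: 3 2-formyl-1,4-phenylene bis(2,2-dimethylpropanoate)
Conditions: PivCl (2.5 equiv), Et3N (3 equiv), DMAP (0.1 equiv), CH2Cl2, 0 °C to rt
Reagents that add atoms: pivaloyl chloride (compound 2), CC(C)(C)C(Cl)=O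
Why: DMAP-catalysed O-acylation (nucleophilic acyl substitution) by the acid chloride should esterify both phenols, the acylpyridinium ion being reactive enough for the ortho phenol that is hydrogen-bonded to the formyl group, while the aldehyde is untouched.

Step 2
Reactants: 3 2-formyl-1,4-phenylene bis(2,2-dimethylpropanoate); 4 benzyl (triphenylphosphoranylidene)acetate
Product: 5 benzyl (2E)-3-[2,5-bis(2,2-dimethylpropanoyloxy)phenyl]prop-2-enoate
Conditions: 4 (1.1 equiv), CH2Cl2, rt
Reagents that add atoms: benzyl (triphenylphosphoranylidene)acetate (compound 4), O=C(C=P(c1ccccc1)(c1ccccc1)c1ccccc1)OCc1ccccc1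
Why: Wittig olefination with a stabilised ylide attacks only the aldehyde, is neutral enough to leave the aryl pivalates intact and should give the E alkene, whose geometry is of no consequence because step 3 saturates it.

Step 3
Reactants: 5 benzyl (2E)-3-[2,5-bis(2,2-dimethylpropanoyloxy)phenyl]prop-2-enoate
Product: 6 3-[2,5-bis(2,2-dimethylpropanoyloxy)phenyl]propanoic acid
Conditions: H2 (1 atm), 10% Pd/C, EtOAc, rt
Reagents that add atoms: none
Why: Heterogeneous catalytic hydrogenation should saturate the cinnamate double bond and hydrogenolyse the benzyl ester in the same operation, releasing the free acid under neutral conditions that neither cleave the aryl pivalates nor allow lactonisation.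

Step 4
Reactants: 6 3-[2,5-bis(2,2-dimethylpropanoyloxy)phenyl]propanoic acid; 7 stearic acid (octadecanoic acid)
Product: 8 2-nonadecyl-1,4-phenylene bis(2,2-dimethylpropanoate)
Conditions: 6 (1 equiv), 7 (8 equiv), NaOMe (5 mol% of total acid), MeOH, 45–50 °C, undivided cell, smooth Pt foil anode and Pt cathode, constant current ca. 0.25 A cm−2, stopped while the electrolyte is still acidic
Reagents that add atoms: stearic acid (compound 7), CCCCCCCCCCCCCCCCCC(=O)O
Why: Above the critical potential a carboxylate layer covers the smooth platinum anode, each carboxylate gives up one electron and CO2, and the 2-arylethyl radical from 6 and the heptadecyl radical from 7, generated side by side at high surface concentration, combine to forge C2'–C3' (mixed Kolbe electrolysis, whose closest precedent is the anodic cross-coupling of 3-arylpropanoic acids with fatty acids). No ring is closed and no stereocentre is created. Cross-coupling over homocoupling is secured statistically by the eightfold excess of inexpensive 7, so that nearly every radical derived from 6 meets a heptadecyl partner, and the hydrocarbon homodimer of 7 is far less polar than 8 and should be removable by crystallisation or chromatography. Radical coupling over carbocation (non-Kolbe) chemistry is secured by the primary, non-benzylic radical centre at C2', by an electron-poor ring that offers little aryl participation, and by smooth Pt, high current density and a weakly acidic, only slightly neutralised medium. Survival of the arene is secured by the two acyloxy groups, which raise its oxidation potential well above that of a free or O-methylated hydroquinone, while the adsorbed carboxylate layer keeps the neutral ring away from the electrode. The bulky pivaloyl groups should resist methanolysis in the electrolyte, which the excess acid keeps acidic to the end, and should disfavour acyl transfer to the neighbouring radical.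

Step 5
Reactants: 8 2-nonadecyl-1,4-phenylene bis(2,2-dimethylpropanoate)
Product: 10 2-nonadecylcyclohexa-2,5-diene-1,4-dione (2-nonadecyl-1,4-benzoquinone), via 2-nonadecylbenzene-1,4-diol 9 (not isolated)
Conditions: NaOMe (3 equiv), degassed THF/MeOH, Ar, rt; then 2 M HCl, FeCl3 (2.5 equiv), H2O, 0 °C to rt
Reagents that add atoms: none
Why: Zemplén-type transesterification by methoxide should remove both aryl pivalates as methyl pivalate because phenoxide is a good leaving group, and after acidification FeCl3 (trivalent iron) performs the standard two-electron hydroquinone-to-quinone oxidation, the argon blanket protecting the hydroquinone dianion and the acid being added before the oxidant so that the base-sensitive quinone never meets methoxide.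

Compound list
1 | 2,5-dihydroxybenzaldehyde | O=Cc1cc(O)ccc1O | starting material
2 | pivaloyl chloride (2,2-dimethylpropanoyl chloride) | CC(C)(C)C(Cl)=O | starting material
3 | 2-formyl-1,4-phenylene bis(2,2-dimethylpropanoate) | CC(C)(C)C(=O)Oc1ccc(OC(=O)C(C)(C)C)c(C=O)c1 | intermediate
4 | benzyl (triphenylphosphoranylidene)acetate | O=C(C=P(c1ccccc1)(c1ccccc1)c1ccccc1)OCc1ccccc1 | starting material
5 | benzyl (2E)-3-[2,5-bis(2,2-dimethylpropanoyloxy)phenyl]prop-2-enoate | CC(C)(C)C(=O)Oc1ccc(OC(=O)C(C)(C)C)c(/C=C/C(=O)OCc2ccccc2)c1 | intermediate
6 | 3-[2,5-bis(2,2-dimethylpropanoyloxy)phenyl]propanoic acid | CC(C)(C)C(=O)Oc1ccc(OC(=O)C(C)(C)C)c(CCC(=O)O)c1 | intermediate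
7 | stearic acid (octadecanoic acid) | CCCCCCCCCCCCCCCCCC(=O)O | starting material
8 | 2-nonadecyl-1,4-phenylene bis(2,2-dimethylpropanoate) | CCCCCCCCCCCCCCCCCCCc1cc(OC(=O)C(C)(C)C)ccc1OC(=O)C(C)(C)C | intermediate
9 | 2-nonadecylbenzene-1,4-diol | CCCCCCCCCCCCCCCCCCCc1cc(O)ccc1O | intermediate (not isolated)
10 | 2-nonadecylcyclohexa-2,5-diene-1,4-dione | CCCCCCCCCCCCCCCCCCCC1=CC(=O)C=CC1=O | target

Total step count: 5. Longest linear sequence: 5 steps (1 → 3 → 5 → 6 → 8 → 10).

Steps most likely to fail

Step 4. The aromatic ring may be oxidised at the anode in competition with the carboxylate. The 2-arylethyl radical may be over-oxidised to a cation and trapped by methanol. Material may be lost to statistical homocoupling, and the anode may be passivated by a waxy hydrocarbon film. The fallback sets out from aldehyde 3 and comes back at 8, building the chain at C1'–C2' by carbonyl olefination instead of radical coupling. Commercial octadecyl(triphenyl)phosphonium bromide is deprotonated with NaN(SiMe3)2 in THF at −78 °C to octadecylidenetriphenylphosphorane F1. Aldehyde 3 is added at −78 °C, so that the formyl group is consumed before the hindered aryl esters can be attacked. The Wittig reaction should give 2-[(1Z)-nonadec-1-en-1-yl]-1,4-phenylene bis(2,2-dimethylpropanoate) F2, expected to be mainly Z, with the geometry of no consequence. Hydrogenation over 10% Pd/C in EtOAc then saturates the double bond to give 8.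

Step 5. Traces of oxygen may degrade the hydroquinone dianion during the basic methanolysis, and methanol or chloride may add to the freshly formed quinone in the one-pot oxidation. The fallback sets out from 8 and comes back at 10, separating the two events and avoiding both base and water at the quinone stage. LiAlH4 in THF at 0 °C cleaves both pivalates reductively, the acyl groups leaving as neopentyl alcohol. After an acidic work-up under argon, 2-nonadecylbenzene-1,4-diol 9 is isolated by crystallisation. It is then oxidised with Ag2O and MgSO4 in Et2O at rt, and filtration should deliver 10. No compound outside the list arises (F0).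

Step 1. Acylation of the ortho phenol may stay incomplete, because it is hydrogen-bonded to the formyl group and must accept a bulky acyl group, so that the reaction stalls at a mono-pivalate. The fallback sets out from 1 and comes back at 5, reversing the order of events. Aldehyde 1 is treated with ylide 4 in CH2Cl2 at rt; stabilised ylides tolerate free phenols, and the mild temperature avoids cyclisation to a coumarin. This should give benzyl (2E)-3-(2,5-dihydroxyphenyl)prop-2-enoate F3, whose ortho phenol is no longer chelated to an aldehyde. Pivaloylation of F3 with 2, Et3N and DMAP in CH2Cl2 then gives 5.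

Further compounds
F1 | step 4 | octadecylidenetriphenylphosphorane | CCCCCCCCCCCCCCCCCC=P(c1ccccc1)(c1ccccc1)c1ccccc1
F2 | step 4 | 2-[(1Z)-nonadec-1-en-1-yl]-1,4-phenylene bis(2,2-dimethylpropanoate) | CCCCCCCCCCCCCCCCC/C=C\c1cc(OC(=O)C(C)(C)C)ccc1OC(=O)C(C)(C)C
F0 | step 5 | none | none
F3 | step 1 | benzyl (2E)-3-(2,5-dihydroxyphenyl)prop-2-enoate | O=C(/C=C/c1cc(O)ccc1O)OCc1ccccc1
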